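**Plan**

1. Locants (elemane numbering): the ring is C5–C10. C10 bears CH3 (C14) and vinyl (C1=C2), C5 bears C4(=C3H2)–C15H2OH, C6 bears OH, C7 bears C11(=C13H2)–C12O2H, C8 bears the acyloxy group, C9 is CH2. Retrosynthesis: take off the C8 acyl group, fold O6/C15 back into a cis-fused α-methylene lactone, mask C12 as a tert-butyl ester, then cut C5–C10 and C7–C8 together to reach the acyclic aldehyde/allylic bromide 25.
2. Enabling feature: the trans pair vinyl (on C10) / prop-1-en-2-yl unit (on C5) of the six-membered ring is the retron of a Cope rearrangement of a cyclodeca-1(10),4-diene, and O8–C8–C7–C11(=C13) is the retron of a γ-selective 2-(alkoxycarbonyl)allyl-metal addition to an aldehyde. The C2–C3 σ bond is a traceless tether and the butenolide C6–O–C15(=O)–C4=C5 a temporary ring.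
3. Forward: the butenolide is built first (ynoate carbinol 9, stannane 11, iodide 12, Negishi coupling with the C8–C3 chain 20). The ten-membered ring then closes at C7–C8 and, in the same flask, contracts by a [3,3] shift to the cyclohexane (C5–C10). Lactone to lactol acetal, O8 acylation, acidolysis and Luche reduction finish the route.
4. Stereochemistry: C6 comes from a catalytic asymmetric alkynylation (step 5). C7 and C8 come from the Barbier ring closure under control of C6. C5 and C10 come from the chair Cope transition state, where the butenolide fixes the face of C5 and the E-C1=C10 geometry fixes C10. The Z side-chain alkene comes from a Z-selective diaryl-phosphonate Horner–Wadsworth–Emmons reaction.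

Key step: step 15

Assumption: (R,R)-ProPhenol is taken to deliver the 4S carbinol 9 (otherwise the enantiomeric ligand is used), and 2-oxoethyl acetate 34 is used as purchased or freshly made by ozonolysis of (Z)-but-2-ene-1,4-diyl diacetate.

**Route**

Step 1
Reactants: 1 tert-butyl acrylate; 2 2,2-dimethoxyacetaldehyde (60 wt% in water)
Product: 3 tert-butyl 3-hydroxy-4,4-dimethoxy-2-methylidenebutanoate (racemic)
Conditions: DABCO (0.5 equiv), 1,4-dioxane/H2O, 23 °C
Reagents that add atoms: none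
Why: Morita–Baylis–Hillman reaction of an acrylate with an activated, non-enolisable α,α-dialkoxy aldehyde; the racemic carbinol centre is erased in step 2.

Step 2
Reactants: 3 tert-butyl 3-hydroxy-4,4-dimethoxy-2-methylidenebutanoate
Product: 4 tert-butyl (2Z)-2-(bromomethyl)-4,4-dimethoxybut-2-enoate
Conditions: NBS, Me2S, CH2Cl2, 0 → 23 °C
Reagents that add atoms: N-bromosuccinimide, O=C1CCC(=O)N1Br
Why: Corey–Kim bromination of a Baylis–Hillman alcohol proceeds with allylic transposition (SN2′ attack of bromide on the alkoxysulfonium salt) to the conjugated trisubstituted enoate, whose preferred geometry has the acetal carbon trans to the ester and cis to CH2Br.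

Step 3
Reactants: 4 tert-butyl (2Z)-2-(bromomethyl)-4,4-dimethoxybut-2-enoate; 5 (4-methoxyphenyl)methanol
Product: 6 tert-butyl (2E)-4,4-dimethoxy-2-{[(4-methoxyphenyl)methoxy]methyl}but-2-enoate
Conditions: Ag2O, 4 Å molecular sieves, CH2Cl2, 23 °C, dark
Reagents that add atoms: none
Why: silver-assisted Williamson etherification (SN2) at the primary allylic bromide should keep the conjugated trisubstituted alkene and its geometry.

Step 4
Reactants: 6 tert-butyl (2E)-4,4-dimethoxy-2-{[(4-methoxyphenyl)methoxy]methyl}but-2-enoate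
Product: 7 tert-butyl (2E)-2-{[(4-methoxyphenyl)methoxy]methyl}-4-oxobut-2-enoate
Conditions: 1 M aq. HCl, THF, 23 °C
Reagents that add atoms: water, O
Why: acid-catalysed acetal hydrolysis in dilute aqueous acid, which the benzylic ether and the tert-butyl ester tolerate; the aldehyde stays trans to the ester, the stable geometry.

Step 5
Reactants: 7 tert-butyl (2E)-2-{[(4-methoxyphenyl)methoxy]methyl}-4-oxobut-2-enoate; 8 methyl prop-2-ynoate
Product: 9 1-tert-butyl 7-methyl (2E,4S)-4-hydroxy-2-{[(4-methoxyphenyl)methoxy]methyl}hept-2-en-5-ynedioate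
Conditions: (R,R)-ProPhenol (20 mol %), Me2Zn, Ph3P=O (40 mol %), toluene, 4 °C; aq. NH4Cl work-up
Reagents that add atoms: none
Why: ProPhenol/dinuclear-zinc catalysed asymmetric alkynylation, in which the zinc alkynylide of the propiolate adds 1,2 to the enal inside the chiral pocket, so that C6 (C4 of 9) is set by the catalyst.

Step 6
Reactants: 9 1-tert-butyl 7-methyl (2E,4S)-4-hydroxy-2-{[(4-methoxyphenyl)methoxy]methyl}hept-2-en-5-ynedioate
Product: 11 tert-butyl (2E)-2-{[(4-methoxyphenyl)methoxy]methyl}-3-[(2S)-5-oxo-4-(tributylstannyl)-2,5-dihydrofuran-2-yl]prop-2-enoate, via hydroxy stannyl diester 10 (not isolated)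
Conditions: Bu3SnH, Pd(PPh3)4 (2 mol %), THF, 0 °C; then PPTS (cat.), 23 °C
Reagents that add atoms: tributyltin hydride, CCCC[SnH](CCCC)CCCC
Why: palladium-catalysed syn-hydrostannation of the ynoate puts tin α to the ester and hydrogen on C5, so the methyl ester and the C6 hydroxyl end cis and lactonise to the butenolide without touching C6.

Step 7
Reactants: 11 tert-butyl (2E)-2-{[(4-methoxyphenyl)methoxy]methyl}-3-[(2S)-5-oxo-4-(tributylstannyl)-2,5-dihydrofuran-2-yl]prop-2-enoate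
Product: 12 tert-butyl (2E)-3-[(2S)-4-iodo-5-oxo-2,5-dihydrofuran-2-yl]-2-{[(4-methoxyphenyl)methoxy]methyl}prop-2-enoate
Conditions: I2, CH2Cl2, 0 °C
Reagents that add atoms: iodine, II
Why: iododestannylation (ipso substitution at the vinyl–tin bond) under neutral conditions, which spares the base-sensitive γ-position C6.

Step 8
Reactants: 13 but-3-yn-1-ol; 14 1-(chloromethyl)-4-methoxybenzene
Product: 15 1-[(but-3-yn-1-yloxy)methyl]-4-methoxybenzene
Conditions: NaH, Bu4NI (cat.), THF/DMF, 0 → 23 °C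
Reagents that add atoms: none
Why: Williamson ether synthesis; the alkoxide forms in preference to the acetylide and is benzylated.

Step 9
Reactants: 15 1-[(but-3-yn-1-yloxy)methyl]-4-methoxybenzene; 16 oxirane
Product: 19 (3E)-6-[(4-methoxyphenyl)methoxy]-4-methylhex-3-en-1-ol, via alkenylalane 17 (not isolated), via lithium alanate 18 (not isolated)
Conditions: Me3Al, Cp2ZrCl2 (25 mol %), CH2Cl2, 0 → 23 °C; then n-BuLi, THF, −78 °C; then 16, −78 → 0 °C
Reagents that add atoms: trimethylaluminium, C[Al](C)C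
Why: Negishi zirconium-catalysed carboalumination adds methyl and aluminium syn across the alkyne, and the derived ate complex opens the epoxide with retention at the alkenyl carbon, which sets the E geometry of C1=C10.

Step 10
Reactants: 19 (3E)-6-[(4-methoxyphenyl)methoxy]-4-methylhex-3-en-1-ol
Product: 20 1-({[(3E)-6-iodo-3-methylhex-3-en-1-yl]oxy}methyl)-4-methoxybenzene
Conditions: I2, PPh3, imidazole, CH2Cl2, 0 °C
Reagents that add atoms: iodine, II
Why: Appel-type iodination (SN2 displacement of the alkoxyphosphonium group by iodide) of a primary alcohol.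

Step 11
Reactants: 20 1-({[(3E)-6-iodo-3-methylhex-3-en-1-yl]oxy}methyl)-4-methoxybenzene; 12 tert-butyl (2E)-3-[(2S)-4-iodo-5-oxo-2,5-dihydrofuran-2-yl]-2-{[(4-methoxyphenyl)methoxy]methyl}prop-2-enoate
Product: 22 tert-butyl (2E)-2-{[(4-methoxyphenyl)methoxy]methyl}-3-[(2R)-4-{(3E)-6-[(4-methoxyphenyl)methoxy]-4-methylhex-3-en-1-yl}-5-oxo-2,5-dihydrofuran-2-yl]prop-2-enoate, via alkylzinc iodide 21 (not isolated)
Conditions: Zn dust, LiCl, THF, 40 °C; then 12, Pd2(dba)3 (2.5 mol %), SPhos (10 mol %), THF, 23 °C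
Reagents that add atoms: none
Why: Negishi sp3–sp2 cross-coupling of an alkylzinc iodide with an α-iodo butenolide; the organozinc is not basic enough to enolise C6, so the stereocentre is kept (its descriptor changes only through priority).

Step 12
Reactants: 22 tert-butyl (2E)-2-{[(4-methoxyphenyl)methoxy]methyl}-3-[(2R)-4-{(3E)-6-[(4-methoxyphenyl)methoxy]-4-methylhex-3-en-1-yl}-5-oxo-2,5-dihydrofuran-2-yl]prop-2-enoate
Product: 23 tert-butyl (2E)-2-(hydroxymethyl)-3-{(2R)-4-[(3E)-6-hydroxy-4-methylhex-3-en-1-yl]-5-oxo-2,5-dihydrofuran-2-yl}prop-2-enoate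
Conditions: DDQ, CH2Cl2/pH 7 buffer, 0 °C
Reagents that add atoms: none
Why: oxidative cleavage of both 4-methoxybenzyl ethers by DDQ under buffered neutral conditions, which avoids base at the doubly activated C6–H.

Step 13
Reactants: 23 tert-butyl (2E)-2-(hydroxymethyl)-3-{(2R)-4-[(3E)-6-hydroxy-4-methylhex-3-en-1-yl]-5-oxo-2,5-dihydrofuran-2-yl}prop-2-enoate
Product: 24 tert-butyl (2Z)-2-(bromomethyl)-3-{(2R)-4-[(3E)-6-hydroxy-4-methylhex-3-en-1-yl]-5-oxo-2,5-dihydrofuran-2-yl}prop-2-enoate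
Conditions: NBS, Me2S, CH2Cl2, −20 → 0 °C
Reagents that add atoms: N-bromosuccinimide, O=C1CCC(=O)N1Br
Why: Corey–Kim halogenation converts allylic alcohols to bromides while saturated primary alcohols are returned unchanged, so only C13–OH is replaced.

Step 14
Reactants: 24 tert-butyl (2Z)-2-(bromomethyl)-3-{(2R)-4-[(3E)-6-hydroxy-4-methylhex-3-en-1-yl]-5-oxo-2,5-dihydrofuran-2-yl}prop-2-enoate
Product: 25 tert-butyl (2Z)-2-(bromomethyl)-3-{(2R)-4-[(3E)-4-methyl-6-oxohex-3-en-1-yl]-5-oxo-2,5-dihydrofuran-2-yl}prop-2-enoate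
Conditions: Dess–Martin periodinane, NaHCO3, CH2Cl2, 0 °C
Reagents that add atoms: none
Why: Dess–Martin oxidation under buffered conditions should give the β,γ-unsaturated aldehyde without conjugation and without touching the allylic bromide; 25 is used at once.

Step 15
Reactants: 25 tert-butyl (2Z)-2-(bromomethyl)-3-{(2R)-4-[(3E)-4-methyl-6-oxohex-3-en-1-yl]-5-oxo-2,5-dihydrofuran-2-yl}prop-2-enoate
Product: 27 tert-butyl 2-[(3aS,4R,6R,7S,7aR)-4-ethenyl-4-methyl-3-methylidene-2-oxo-6-[(trimethylsilyl)oxy]octahydro-1-benzofuran-7-yl]prop-2-enoate, via butenolide-bridged cyclodecadiene 26 (not isolated)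
Conditions: CrCl2 (15 mol %), Mn powder, Me3SiCl, THF, 23 °C, 25 added over 12 h (final 2 mM); then toluene added, THF distilled off, 100 °C
Reagents that add atoms: chlorotrimethylsilane, C[Si](C)(C)Cl
Why: CrCl2, turned over by Mn/Me3SiCl, converts the allylic bromide into a trivalent 2-(alkoxycarbonyl)allylchromium that adds through its γ-carbon C7 to the tethered aldehyde C8 in a six-membered Zimmerman–Traxler array (Nozaki–Hiyama–Kishi/Barbier macrocyclisation, the closest precedent being germacranolide ring closures), and the resulting (E,E)-cyclodeca-1(10),4-diene 26 then undergoes the germacrene-to-elemene Cope rearrangement on heating, forming C5–C10 and breaking C2–C3. The ten-membered ring closes by 10-exo-trig attack on the aldehyde, and the cyclohexane closes transannularly through the chair–chair [3,3] transition state, which consumes the ten-membered ring. At C7, allylic 1,3-strain with the cis CH2Cr group keeps H6 in the alkene plane and the chain anchored at C4 can only reach the face syn to C5 and anti to O6, so C11 ends trans to O6; at C8, the Z-allyl unit places C6 axial and the aldehyde chain equatorial in the chair, so O8 ends cis to C11. At C5, the planar butenolide lets C10 bond only on the face that carries C7, so C4 ends cis to O6; at C10, the chair geometry with the E-C1=C10 alkene puts the methyl axial, so the new vinyl group is trans to the C5 alkenyl group. The step needs ring closure over oligomerisation and addition to the aldehyde only, which slow addition at high dilution and the carbonyl selectivity of allylchromium should secure; silylation of O8 blocks lactonisation onto the tert-butyl ester, and relief of ten-membered-ring strain drives the Cope step.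

Step 16
Reactants: 27 tert-butyl 2-[(3aS,4R,6R,7S,7aR)-4-ethenyl-4-methyl-3-methylidene-2-oxo-6-[(trimethylsilyl)oxy]octahydro-1-benzofuran-7-yl]prop-2-enoate
Product: 29 tert-butyl 2-[(3aS,4R,6R,7R,7aR)-4-ethenyl-6-hydroxy-2-methoxy-4-methyl-3-methylideneoctahydro-1-benzofuran-7-yl]prop-2-enoate (C2 epimers), via silyl-protected lactol 28 (not isolated)
Conditions: i-Bu2AlH (1.2 equiv), CH2Cl2, −78 °C; aq. potassium sodium tartrate work-up; then MeOH, PPTS (cat.), 23 °C
Reagents that add atoms: methanol, CO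
Why: half-reduction of the strained γ-lactone by i-Bu2AlH at −78 °C should outrun attack on the hindered tert-butyl ester, and PPTS/MeOH then turns the lactol into its methyl acetal (masking O6 and C15 together) and cleaves the trimethylsilyl ether, leaving O8 as the only free hydroxyl; no ring stereocentre changes.

Step 17
Reactants: 30 diphenyl phosphonate (diphenyl phosphite); 31 tert-butyl bromoacetate
Product: 32 tert-butyl 2-(diphenoxyphosphoryl)acetate
Conditions: Et3N, CH2Cl2, 0 → 23 °C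
Reagents that add atoms: none
Why: Michaelis–Becker-type P-alkylation of the phosphite anion with an α-bromo ester.

Step 18
Reactants: 32 tert-butyl 2-(diphenoxyphosphoryl)acetate
Product: 33 tert-butyl 2-(diphenoxyphosphoryl)propanoate (racemic)
Conditions: NaH, MeI, DMSO/THF, 0 → 23 °C
Reagents that add atoms: iodomethane, CI
Why: C-methylation of the stabilised phosphonate carbanion.

Step 19
Reactants: 33 tert-butyl 2-(diphenoxyphosphoryl)propanoate; 34 2-oxoethyl acetate
Product: 35 tert-butyl (2Z)-4-(acetyloxy)-2-methylbut-2-enoate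
Conditions: NaH, THF, −78 → 0 °C
Reagents that add atoms: none
Why: Horner–Wadsworth–Emmons olefination with a diaryl phosphonate, in which fast irreversible collapse of the kinetic oxaphosphetane gives the Z-trisubstituted enoate (ester cis to CH2OAc).

Step 20
Reactants: 35 tert-butyl (2Z)-4-(acetyloxy)-2-methylbut-2-enoate
Product: 36 (2Z)-4-(acetyloxy)-2-methylbut-2-enoic acid
Conditions: TFA, CH2Cl2, 0 °C
Reagents that add atoms: none
Why: acidolysis of the tert-butyl ester (loss of 2-methylpropene) frees the acid without base, so the Z geometry and the acetate are kept and no free γ-hydroxyl is present to lactonise.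

Step 21
Reactants: 29 tert-butyl 2-[(3aS,4R,6R,7R,7aR)-4-ethenyl-6-hydroxy-2-methoxy-4-methyl-3-methylideneoctahydro-1-benzofuran-7-yl]prop-2-enoate; 36 (2Z)-4-(acetyloxy)-2-methylbut-2-enoic acid
Product: 38 tert-butyl 2-[(3aS,4R,6R,7R,7aR)-6-{[(2Z)-4-(acetyloxy)-2-methylbut-2-enoyl]oxy}-4-ethenyl-2-methoxy-4-methyl-3-methylideneoctahydro-1-benzofuran-7-yl]prop-2-enoate (C2 epimers), via mixed anhydride 37 (not isolated)
Conditions: 2,4,6-trichlorobenzoyl chloride, Et3N, toluene, 23 °C; then 29, DMAP (0.3 equiv), 40 °C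
Reagents that add atoms: none
Why: Yamaguchi esterification, the usual way to acylate with Z-2-methylbut-2-enoic (angelate-type) acids with little Z-to-E isomerisation; O8 is the only free hydroxyl and reacts with retention at C8.

Step 22
Reactants: 38 tert-butyl 2-[(3aS,4R,6R,7R,7aR)-6-{[(2Z)-4-(acetyloxy)-2-methylbut-2-enoyl]oxy}-4-ethenyl-2-methoxy-4-methyl-3-methylideneoctahydro-1-benzofuran-7-yl]prop-2-enoate
Product: 39 2-[(3aS,4R,6R,7R,7aR)-6-{[(2Z)-4-(acetyloxy)-2-methylbut-2-enoyl]oxy}-4-ethenyl-2-hydroxy-4-methyl-3-methylideneoctahydro-1-benzofuran-7-yl]prop-2-enoic acid (C2 epimers)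
Conditions: TFA/CH2Cl2/H2O (10:10:1), 0 °C
Reagents that add atoms: water, O
Why: one acid treatment cleaves the tert-butyl ester and hydrolyses the methyl acetal to the lactol; O6 stays tied in the lactol and O8 is acylated, so the free acid has no hydroxyl to lactonise onto.

Step 23
Reactants: 39 2-[(3aS,4R,6R,7R,7aR)-6-{[(2Z)-4-(acetyloxy)-2-methylbut-2-enoyl]oxy}-4-ethenyl-2-hydroxy-4-methyl-3-methylideneoctahydro-1-benzofuran-7-yl]prop-2-enoic acid
Product: 40 2-[(1S,2R,3S,4R,6R)-6-{[(2Z)-4-(acetyloxy)-2-methylbut-2-enoyl]oxy}-4-ethenyl-2-hydroxy-3-(3-hydroxyprop-1-en-2-yl)-4-methylcyclohexyl]prop-2-enoic acid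
Conditions: NaBH4, CeCl3·7H2O, MeOH, −20 → 0 °C; then aq. NaH2PO4 to pH 5
Reagents that add atoms: none
Why: Luche reduction of the lactol through its open hydroxy-enal form delivers hydride 1,2 to the 2-substituted acrolein, which gives C15H2OH and frees O6–H, while the carboxylate, the enoate ester and the acetate should not be reduced at this temperature; no stereocentre is touched.

**Compound list**

1 | tert-butyl acrylate | C=CC(=O)OC(C)(C)C | starting material
2 | 2,2-dimethoxyacetaldehyde | COC(OC)C=O | starting material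
3 | tert-butyl 3-hydroxy-4,4-dimethoxy-2-methylidenebutanoate (racemic) | COC(OC)C(O)C(=C)C(=O)OC(C)(C)C | intermediate
4 | tert-butyl (2Z)-2-(bromomethyl)-4,4-dimethoxybut-2-enoate | COC(OC)/C=C(\CBr)C(=O)OC(C)(C)C | intermediate
5 | (4-methoxyphenyl)methanol | COc1ccc(CO)cc1 | starting material
6 | tert-butyl (2E)-4,4-dimethoxy-2-{[(4-methoxyphenyl)methoxy]methyl}but-2-enoate | COC(OC)/C=C(\COCc1ccc(OC)cc1)C(=O)OC(C)(C)C | intermediate
7 | tert-butyl (2E)-2-{[(4-methoxyphenyl)methoxy]methyl}-4-oxobut-2-enoate | O=C/C=C(\COCc1ccc(OC)cc1)C(=O)OC(C)(C)C | intermediate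
8 | methyl prop-2-ynoate | C#CC(=O)OC | starting material
9 | 1-tert-butyl 7-methyl (2E,4S)-4-hydroxy-2-{[(4-methoxyphenyl)methoxy]methyl}hept-2-en-5-ynedioate | COC(=O)C#C[C@@H](O)/C=C(\COCc1ccc(OC)cc1)C(=O)OC(C)(C)C | intermediate
10 | 1-tert-butyl 7-methyl (2E,4S,5E)-4-hydroxy-2-{[(4-methoxyphenyl)methoxy]methyl}-6-(tributylstannyl)hepta-2,5-dienedioate | COC(=O)/C(=C\[C@@H](O)/C=C(\COCc1ccc(OC)cc1)C(=O)OC(C)(C)C)[Sn](CCCC)(CCCC)CCCC | intermediate
11 | tert-butyl (2E)-2-{[(4-methoxyphenyl)methoxy]methyl}-3-[(2S)-5-oxo-4-(tributylstannyl)-2,5-dihydrofuran-2-yl]prop-2-enoate | CCCC[Sn](CCCC)(CCCC)C1=C[C@@H](OC1=O)/C=C(\COCc2ccc(OC)cc2)C(=O)OC(C)(C)C | intermediate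
12 | tert-butyl (2E)-3-[(2S)-4-iodo-5-oxo-2,5-dihydrofuran-2-yl]-2-{[(4-methoxyphenyl)methoxy]methyl}prop-2-enoate | IC1=C[C@@H](OC1=O)/C=C(\COCc2ccc(OC)cc2)C(=O)OC(C)(C)C | intermediate
13 | but-3-yn-1-ol | C#CCCO | starting material
14 | 1-(chloromethyl)-4-methoxybenzene | COc1ccc(CCl)cc1 | starting material
15 | 1-[(but-3-yn-1-yloxy)methyl]-4-methoxybenzene | C#CCCOCc1ccc(OC)cc1 | intermediate
16 | oxirane | C1CO1 | starting material
17 | {(1E)-4-[(4-methoxyphenyl)methoxy]-2-methylbut-1-en-1-yl}dimethylalumane | C[Al](C)/C=C(\C)CCOCc1ccc(OC)cc1 | intermediate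
18 | lithium butyl{(1E)-4-[(4-methoxyphenyl)methoxy]-2-methylbut-1-en-1-yl}dimethylaluminate | [Li+].CCCC[Al-](C)(C)/C=C(\C)CCOCc1ccc(OC)cc1 | intermediate
19 | (3E)-6-[(4-methoxyphenyl)methoxy]-4-methylhex-3-en-1-ol | OCC/C=C(\C)CCOCc1ccc(OC)cc1 | intermediate
20 | 1-({[(3E)-6-iodo-3-methylhex-3-en-1-yl]oxy}methyl)-4-methoxybenzene | ICC/C=C(\C)CCOCc1ccc(OC)cc1 | intermediate
21 | iodo{(3E)-6-[(4-methoxyphenyl)methoxy]-4-methylhex-3-en-1-yl}zinc | I[Zn]CC/C=C(\C)CCOCc1ccc(OC)cc1 | intermediate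
22 | tert-butyl (2E)-2-{[(4-methoxyphenyl)methoxy]methyl}-3-[(2R)-4-{(3E)-6-[(4-methoxyphenyl)methoxy]-4-methylhex-3-en-1-yl}-5-oxo-2,5-dihydrofuran-2-yl]prop-2-enoate | COc1ccc(COCC/C(C)=C/CCC2=C[C@@H](OC2=O)/C=C(\COCc3ccc(OC)cc3)C(=O)OC(C)(C)C)cc1 | intermediate
23 | tert-butyl (2E)-2-(hydroxymethyl)-3-{(2R)-4-[(3E)-6-hydroxy-4-methylhex-3-en-1-yl]-5-oxo-2,5-dihydrofuran-2-yl}prop-2-enoate | OCC/C(C)=C/CCC1=C[C@@H](OC1=O)/C=C(\CO)C(=O)OC(C)(C)C | intermediate
24 | tert-butyl (2Z)-2-(bromomethyl)-3-{(2R)-4-[(3E)-6-hydroxy-4-methylhex-3-en-1-yl]-5-oxo-2,5-dihydrofuran-2-yl}prop-2-enoate | OCC/C(C)=C/CCC1=C[C@@H](OC1=O)/C=C(\CBr)C(=O)OC(C)(C)C | intermediate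
25 | tert-butyl (2Z)-2-(bromomethyl)-3-{(2R)-4-[(3E)-4-methyl-6-oxohex-3-en-1-yl]-5-oxo-2,5-dihydrofuran-2-yl}prop-2-enoate | O=CC/C(C)=C/CCC1=C[C@@H](OC1=O)/C=C(\CBr)C(=O)OC(C)(C)C | intermediate
26 | tert-butyl (1(10)E,6R,7S,8R)-15-oxo-8-[(trimethylsilyl)oxy]-6,15-epoxygermacra-1(10),4,11(13)-trien-12-oate (ten-membered ring C1–C10; butenolide C6–O–C15(=O)–C4=C5, C3 trans to C6 across C4=C5) | C[Si](C)(C)O[C@@H]1C/C(C)=C/CC/C2=C/[C@@H](OC2=O)[C@@H]1C(=C)C(=O)OC(C)(C)C | intermediate
27 | tert-butyl 2-[(3aS,4R,6R,7S,7aR)-4-ethenyl-4-methyl-3-methylidene-2-oxo-6-[(trimethylsilyl)oxy]octahydro-1-benzofuran-7-yl]prop-2-enoate | C=C[C@@]1(C)C[C@@H](O[Si](C)(C)C)[C@@H](C(=C)C(=O)OC(C)(C)C)[C@H](OC(=O)C2=C)[C@@H]12 | intermediate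
28 | tert-butyl 2-[(3aS,4R,6R,7S,7aR)-4-ethenyl-2-hydroxy-4-methyl-3-methylidene-6-[(trimethylsilyl)oxy]octahydro-1-benzofuran-7-yl]prop-2-enoate (C2 epimers) | C=C[C@@]1(C)C[C@@H](O[Si](C)(C)C)[C@@H](C(=C)C(=O)OC(C)(C)C)[C@H](OC(O)C2=C)[C@@H]12 | intermediate
29 | tert-butyl 2-[(3aS,4R,6R,7R,7aR)-4-ethenyl-6-hydroxy-2-methoxy-4-methyl-3-methylideneoctahydro-1-benzofuran-7-yl]prop-2-enoate (C2 epimers) | C=C[C@@]1(C)C[C@@H](O)[C@@H](C(=C)C(=O)OC(C)(C)C)[C@H](OC(OC)C2=C)[C@@H]12 | intermediate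
30 | diphenyl phosphonate (diphenyl phosphite) | O=[PH](Oc1ccccc1)Oc1ccccc1 | starting material
31 | tert-butyl bromoacetate | BrCC(=O)OC(C)(C)C | starting material
32 | tert-butyl 2-(diphenoxyphosphoryl)acetate | O=C(CP(=O)(Oc1ccccc1)Oc1ccccc1)OC(C)(C)C | intermediate
33 | tert-butyl 2-(diphenoxyphosphoryl)propanoate (racemic) | CC(C(=O)OC(C)(C)C)P(=O)(Oc1ccccc1)Oc1ccccc1 | intermediate
34 | 2-oxoethyl acetate | CC(=O)OCC=O | starting material
35 | tert-butyl (2Z)-4-(acetyloxy)-2-methylbut-2-enoate | CC(=O)OC/C=C(/C)C(=O)OC(C)(C)C | intermediate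
36 | (2Z)-4-(acetyloxy)-2-methylbut-2-enoic acid | CC(=O)OC/C=C(/C)C(=O)O | intermediate
37 | (2Z)-4-(acetyloxy)-2-methylbut-2-enoic 2,4,6-trichlorobenzoic anhydride | CC(=O)OC/C=C(/C)C(=O)OC(=O)c1c(Cl)cc(Cl)cc1Cl | intermediate
38 | tert-butyl 2-[(3aS,4R,6R,7R,7aR)-6-{[(2Z)-4-(acetyloxy)-2-methylbut-2-enoyl]oxy}-4-ethenyl-2-methoxy-4-methyl-3-methylideneoctahydro-1-benzofuran-7-yl]prop-2-enoate (C2 epimers) | C=C[C@@]1(C)C[C@@H](OC(=O)/C(C)=C\COC(C)=O)[C@@H](C(=C)C(=O)OC(C)(C)C)[C@H](OC(OC)C2=C)[C@@H]12 | intermediate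
39 | 2-[(3aS,4R,6R,7R,7aR)-6-{[(2Z)-4-(acetyloxy)-2-methylbut-2-enoyl]oxy}-4-ethenyl-2-hydroxy-4-methyl-3-methylideneoctahydro-1-benzofuran-7-yl]prop-2-enoic acid (C2 epimers) | C=C[C@@]1(C)C[C@@H](OC(=O)/C(C)=C\COC(C)=O)[C@@H](C(=C)C(=O)O)[C@H](OC(O)C2=C)[C@@H]12 | intermediate
40 | 2-[(1S,2R,3S,4R,6R)-6-{[(2Z)-4-(acetyloxy)-2-methylbut-2-enoyl]oxy}-4-ethenyl-2-hydroxy-3-(3-hydroxyprop-1-en-2-yl)-4-methylcyclohexyl]prop-2-enoic acid | C=C[C@@]1(C)C[C@@H](OC(=O)/C(C)=C\COC(C)=O)[C@@H](C(=C)C(=O)O)[C@H](O)[C@@H]1C(=C)CO | target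

**Count and risks**

Total step count: 23. Longest linear sequence: 16 (steps 1–7, 11–16, 21–23).

Steps most likely to fail:

Step 15. The ten-membered ring closure may lose out to oligomerisation or protodebromination, the aldehyde may add to the wrong face of the allyl unit, or the Cope shift may stall. The fallback separates the two bond formations and closes the ten-membered ring at C3–C4 instead. It sets out from 12 and 20 and comes back at 27. DDQ on 12 should give tert-butyl (2E)-2-(hydroxymethyl)-3-[(2S)-4-iodo-5-oxo-2,5-dihydrofuran-2-yl]prop-2-enoate F1, and NBS/Me2S should convert it into tert-butyl (2Z)-2-(bromomethyl)-3-[(2S)-4-iodo-5-oxo-2,5-dihydrofuran-2-yl]prop-2-enoate F2. DDQ on 20 should give (3E)-6-iodo-3-methylhex-3-en-1-ol F3, which Dess–Martin periodinane oxidises to (3E)-6-iodo-3-methylhex-3-enal F4. An intermolecular indium-mediated Barbier reaction of F2 with F4 (In, THF/H2O) should give tert-butyl (3R,4R,6E)-4-hydroxy-9-iodo-3-[(2S)-4-iodo-5-oxo-2,5-dihydrofuran-2-yl]-6-methyl-2-methylidenenon-6-enoate F5, whose diastereomers can be separated at this open-chain stage. Me3SiCl/imidazole should give tert-butyl (3S,4R,6E)-9-iodo-3-[(2S)-4-iodo-5-oxo-2,5-dihydrofuran-2-yl]-6-methyl-2-methylidene-4-[(trimethylsilyl)oxy]non-6-enoate F6. Zinc insertion into the alkyl iodide of F6 (Zn dust, LiCl) and slow addition to Pd2(dba)3/SPhos should close C3–C4 by intramolecular Negishi coupling to 26, which is heated in toluene in a separate operation to give 27.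

Step 16. The hydride may also reduce the acrylate ester, or methanol may be captured with allylic transposition or conjugate addition during acetal formation. The fallback avoids the acetal and protects by silylation instead. It sets out from crude lactol 28 and comes back at 40. Luche reduction of 28 (NaBH4, CeCl3·7H2O, MeOH) with loss of the trimethylsilyl group should give tert-butyl 2-[(1R,2R,3S,4R,6R)-4-ethenyl-2,6-dihydroxy-3-(3-hydroxyprop-1-en-2-yl)-4-methylcyclohexyl]prop-2-enoate F7. Selective silylation of the primary allylic alcohol (TBSCl, imidazole, −20 °C) should give tert-butyl 2-[(1R,2R,3S,4R,6R)-3-(3-{[tert-butyl(dimethyl)silyl]oxy}prop-1-en-2-yl)-4-ethenyl-2,6-dihydroxy-4-methylcyclohexyl]prop-2-enoate F8. Yamaguchi esterification with 36 at the less hindered O8 (O6 is flanked by two branched carbons) should give tert-butyl 2-[(1S,2R,3S,4R,6R)-6-{[(2Z)-4-(acetyloxy)-2-methylbut-2-enoyl]oxy}-3-(3-{[tert-butyl(dimethyl)silyl]oxy}prop-1-en-2-yl)-4-ethenyl-2-hydroxy-4-methylcyclohexyl]prop-2-enoate F9. TFA/CH2Cl2/H2O then removes the silyl ether and the tert-butyl ester to give 40.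

Step 21. The Z-enoyl unit may isomerise to E during activation, or the hindered C8 hydroxyl may acylate slowly. The fallback builds the Z alkene on the substrate. It sets out from 29 and comes back at 38. Carbodiimide coupling of 29 with 2-[bis(2,2,2-trifluoroethoxy)phosphoryl]propanoic acid (DCC, DMAP) should give tert-butyl 2-[(3aS,4R,6R,7R,7aR)-6-({2-[bis(2,2,2-trifluoroethoxy)phosphoryl]propanoyl}oxy)-4-ethenyl-2-methoxy-4-methyl-3-methylideneoctahydro-1-benzofuran-7-yl]prop-2-enoate F10. Still–Gennari olefination of F10 with 34 (KN(SiMe3)2, 18-crown-6, THF, −78 °C) should then give 38 with the Z geometry set kinetically.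

**Further compounds**

F1 | step 15 | tert-butyl (2E)-2-(hydroxymethyl)-3-[(2S)-4-iodo-5-oxo-2,5-dihydrofuran-2-yl]prop-2-enoate | IC1=C[C@@H](OC1=O)/C=C(\CO)C(=O)OC(C)(C)C
F2 | step 15 | tert-butyl (2Z)-2-(bromomethyl)-3-[(2S)-4-iodo-5-oxo-2,5-dihydrofuran-2-yl]prop-2-enoate | IC1=C[C@@H](OC1=O)/C=C(\CBr)C(=O)OC(C)(C)C
F3 | step 15 | (3E)-6-iodo-3-methylhex-3-en-1-ol | OCC/C(C)=C/CCI
F4 | step 15 | (3E)-6-iodo-3-methylhex-3-enal | O=CC/C(C)=C/CCI
F5 | step 15 | tert-butyl (3R,4R,6E)-4-hydroxy-9-iodo-3-[(2S)-4-iodo-5-oxo-2,5-dihydrofuran-2-yl]-6-methyl-2-methylidenenon-6-enoate | ICC/C=C(\C)C[C@@H](O)[C@@H](C(=C)C(=O)OC(C)(C)C)[C@@H]1OC(=O)C(I)=C1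
F6 | step 15 | tert-butyl (3S,4R,6E)-9-iodo-3-[(2S)-4-iodo-5-oxo-2,5-dihydrofuran-2-yl]-6-methyl-2-methylidene-4-[(trimethylsilyl)oxy]non-6-enoate | ICC/C=C(\C)C[C@@H](O[Si](C)(C)C)[C@@H](C(=C)C(=O)OC(C)(C)C)[C@@H]1OC(=O)C(I)=C1
F7 | step 16 | tert-butyl 2-[(1R,2R,3S,4R,6R)-4-ethenyl-2,6-dihydroxy-3-(3-hydroxyprop-1-en-2-yl)-4-methylcyclohexyl]prop-2-enoate | C=C[C@@]1(C)C[C@@H](O)[C@@H](C(=C)C(=O)OC(C)(C)C)[C@H](O)[C@@H]1C(=C)CO
F8 | step 16 | tert-butyl 2-[(1R,2R,3S,4R,6R)-3-(3-{[tert-butyl(dimethyl)silyl]oxy}prop-1-en-2-yl)-4-ethenyl-2,6-dihydroxy-4-methylcyclohexyl]prop-2-enoate | C=C[C@@]1(C)C[C@@H](O)[C@@H](C(=C)C(=O)OC(C)(C)C)[C@H](O)[C@@H]1C(=C)CO[Si](C)(C)C(C)(C)C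
F9 | step 16 | tert-butyl 2-[(1S,2R,3S,4R,6R)-6-{[(2Z)-4-(acetyloxy)-2-methylbut-2-enoyl]oxy}-3-(3-{[tert-butyl(dimethyl)silyl]oxy}prop-1-en-2-yl)-4-ethenyl-2-hydroxy-4-methylcyclohexyl]prop-2-enoate | C=C[C@@]1(C)C[C@@H](OC(=O)/C(C)=C\COC(C)=O)[C@@H](C(=C)C(=O)OC(C)(C)C)[C@H](O)[C@@H]1C(=C)CO[Si](C)(C)C(C)(C)C
F10 | step 21 | tert-butyl 2-[(3aS,4R,6R,7R,7aR)-6-({2-[bis(2,2,2-trifluoroethoxy)phosphoryl]propanoyl}oxy)-4-ethenyl-2-methoxy-4-methyl-3-methylideneoctahydro-1-benzofuran-7-yl]prop-2-enoate | C=C[C@@]1(C)C[C@@H](OC(=O)C(C)P(=O)(OCC(F)(F)F)OCC(F)(F)F)[C@@H](C(=C)C(=O)OC(C)(C)C)[C@H](OC(OC)C2=C)[C@@H]12
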